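| flask | electrophile | free base | gas | scavenger | remark | time |
|---|---|---|---|---|---|---|
| Saturday's | 12 mM | 18 mM | 1.4 mM (held) | 25 mM | run made earlier |  |
| Monday's | 12 mM | 18 mM | 1.4 mM (held) | 40 mM | run made earlier |  |
| Thursday's | 12 mM | 36 mM | 1.4 mM (held) | 18 mM | run made earlier |  |
| flask | 12 mM | 18.0 mM | 1.4 mM (held) | 18.0 mM |  | 10 d |

| run | time / d | electrophile / % | target / % |
|---|---|---|---|
| Saturday's | 0.500 | 57.9 | 5.1 |
| Saturday's | 0.833 | 56.7 | 9.3 |
| Saturday's | 1.67 | 49.3 | 19.7 |
| Saturday's | 3.00 | 39.9 | 34.4 |
| Saturday's | 6.00 | 22.6 | 61.8 |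
| Monday's | 1.25 | 51.9 | 14.7 |
| Monday's | 2.50 | 43.3 | 28.8 |
| Monday's | 4.00 | 33.2 | 45.4 |
| Monday's | 5.00 | 27.1 | 54.9 |
| Monday's | 6.00 | 22.0 | 63.2 |
| Thursday's | 0.500 | 58.2 | 5.9 |
| Thursday's | 0.833 | 55.7 | 9.7 |
| Thursday's | 1.67 | 50.4 | 19.9 |
| Thursday's | 3.00 | 39.8 | 35.2 |
| Thursday's | 6.00 | 22.1 | 63.9 |

(scatter of a reading: 0.5 percentage points)

- the numbers in the tables scatter with a standard deviation of 0.5 percentage points
- at the start none of the gas is in solution
- what has gone from electrophile into another species counts as reacted, even if it can come back
- the earlier runs do not show how much of nucleophile is bound; that part of a forecast is a guess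

- part of the electrophile that has reacted at 10 d
- share of the unused nucleophile that is free and not bound as protonated nucleophile, at 10 d

1. The easy step is to count the target peak as the electrophile reacted. Saturday's run refuses this: target is 0.121 of the reacted part at 0.500 d and 0.798 at 6.00 d, so the rule of thumb fails at both readings.

2. The correction is the missing part, what is neither electrophile nor target. Pooled over one reading from each run, despite their different base and scavenger, it gives the gap ratio 0.621, the missing part over the electrophile left.

3. Taking the gap ratio as constant from the first readings on, c(electrophile) is what is not target, divided by 1 plus the gap ratio, all in percent of the electrophile charged.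

4. In Saturday's run, which differs from the flask in scavenger, what is not target decays at 0.141 d⁻¹ up to 3.00 d, then at 0.180 d⁻¹, faster. Carrying this later constant, read from Saturday's run, to 10 d in the flask, this reckoning gives 88.5% reacted, probably low because the constant was rising. It gives no free share.

5. The forecast gives 91% reacted, above this reckoning, and 85% free, reasoning that “the nucleophile is probably mostly free”.

6. The flask gives 91.4% reacted and 10.3% free, with 10.0 mM of protonated nucleophile beside 1.15 mM of nucleophile at 10.0 d.

    gas ⇌ nucleophile, rate k1*(csat - [nucleophile]) (kL = 4.39 × 10⁻⁵ s⁻¹)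
    nucleophile + acid set free ⇌ protonated nucleophile, settled at all times (K = 4.60 × 10⁶ M⁻¹)
    electrophile + nucleophile → acid set free + target (k = 0.00443 M⁻¹ s⁻¹)
    acid set free + scavenger → scavenged by-product (k = 0.00733 M⁻¹ s⁻¹)
    acid set free + free base ⇌ salt of the base, settled at all times (K = 2800 M⁻¹)
    electrophile ⇌ dormant form (K = 0.620, k = 9.62 × 10⁻⁵ s⁻¹)
    acid set free + free base ⇌ idle adduct, settled at all times (K = 21.7 M⁻¹)

In the flask, electrophile and dormant form relax by their own step with a half-life of 0.766 h, a pre-equilibrium far faster than the step to target, which alone gives electrophile a half-life of 1.6 d at 10.0 d. The gap ratio turns the flask's 85.9% of target into 8.70% of electrophile, against 8.65% in the flask, and the 93.0% of target in the neighbour flask with 4.8 mM of electrophile into 4.32%, against 4.30% there.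

Readings and results are calculated with made-up constants, noise included.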